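The vessel is closed, stirred and isothermal, and I count everything as a fraction of the starting material charged.

| setting | blue | noon | autumn |
|---|---|---|---|
| starting material | 0.30 M | 0.20 M | 0.20 M |
| temperature | 25 °C | 25 °C | 50 °C |
| remark | run made earlier |  |  |
| time |  | 1.5 h | 1.5 h |

blue run (percent of the starting material charged)

| time / min | ring / % | starting material / % |
|---|---|---|
| 1.00 | 4.3 | 65.5 |
| 3.00 | 8.1 | 41.3 |
| 6.00 | 10.7 | 33.6 |
| 10.0 | 13.2 | 30.4 |

(each reading ± 0.5 percentage points)

- the earlier runs do not show what temperature does; that part of a forecast is a guess

- the flask that comes out highest in amount of ring, in percent of the starting material charged, or "all alike" when all lie within 1.5 percentage points (noon / autumn / all alike)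
- ring at the end, in percent of the starting material charged, noon
- ring at the end, in percent of the starting material charged, autumn

The blue run shows a ladder of rates. On the fastest rung, free starting material falls to 65.5% by 1.00 min, with ring at 4.3% and 30.2% unseen. On the next rung the fall nearly stops: free starting material stands at 30.4% at 10.0 min. I read this as a pre-equilibrium and assume that two starting material enter each unseen unit, which one charge cannot test. The last reading gives 20.3 /M for the hold, the unseen fraction over the charge and over the square of the free fraction.

On the slowest rung of the blue run, ring gains 0.0195 /min per unit of free fraction. That is a span of 51.3 min, shorter than the 90 min of noon, so noon has 1.76 spans. For noon the hold times the charge is 4.07. The free fraction, 1.76 times it as ring, and 4.07 times its square must fill the charge. Putting ring back until the balance agrees with itself, I get 26.2% free and 46.0% ring. The runs do not show temperature, so I reckon no autumn.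

The forecast gives 29% for noon, 39% for autumn, and autumn highest: “At 50 °C the remaining material is nearly consumed, capping ring near 40%, though selectivity is a guess.” My noon ring is higher than its figure.

Noon ends with 34.8% ring and autumn with 27.8%, so noon is highest.

    ring ⇌ isomer of the product (K = 0.540, k = 0.200 /min, Ea = 82.0 kJ/mol, ΔH = −32.0 kJ/mol)
    starting material ⇌ ring (K = 1.40, k = 0.0570 /min, Ea = 88.0 kJ/mol, ΔH = −22.0 kJ/mol)
    2 starting material ⇌ open dimer (K = 7.70 /M, k = 0.840 /M/min, Ea = 72.0 kJ/mol, ΔH = −18.0 kJ/mol)
    (constants at 25 °C)

Noon holds 25.7% free starting material, 20.7% open dimer and 18.7% isomer of the product, and my ring stands 11 percentage points above its 34.8%. The neighbouring flask is noon with 0.80 M charged. There the hold times the charge is 16.3, and the same balance gives 17.7% free and 31.2% ring. That neighbouring flask ends with 18.7% free starting material, 43.5% open dimer, 13.2% isomer of the product and 24.6% ring.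

Readings and results were computed from invented constants, and the scatter is random.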